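**Retrosynthetic overview**

1. Ring numbering: C1 = CH bearing the propenoic acid, C2 = CH–OH, C3 = CH bearing C(=CH2)CH2OH, C4 = C(CH3)(CH=CH2), C5 = CH2, C6 = CH–O–acyl. The target is traced back, through fluoride unmasking and acylation of the C6 hydroxyl, to diol ester 24.
2. Key disconnection C1–C2: the cyclohexane, the only ring, is closed last by intramolecular umpolung allylation of the C2 aldehyde by a 2-(oxiran-2-yl)acrylate whose epoxide carbons are C1 and C6 (open-chain epoxy aldehyde 22).
3. Enabling feature: C1 carries the 1-carboxyethenyl group and lies between the oxygenated ring carbons C2 and C6. The array C6(O)–C1[C(=CH2)CO2H]–C2(OH) is the 2-(1-carboxyvinyl)-1,3-diol that a δ-oxygenated 2-(alkoxycarbonyl)allyl metal delivers to an aldehyde, the exocyclic methylene being the former metal-bearing carbon.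
4. 22 comes from Shi epoxidation (sets C6) of a 2-(alkoxycarbonyl)-1,3-diene, made by Horner–Wadsworth–Emmons olefination of a lactol, itself from alkyne hydroboration–oxidation. C3 and C4 come from an enantioselective ester-enolate Claisen rearrangement of a (Z)-enynyl ester built from itaconic anhydride.
5. Order of ring formation: only the temporary lactol 13 exists before the key step; the cyclohexane is formed in step 12.

Key step: step 12

Remark: the (R,R)-bromoborane is assumed to give the (2R,3R)-acid 9; if its facial preference proves opposite, the (S,S)-reagent is used with no other change.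
Remark: the L-fructose-derived ketone in step 10 is chosen by analogy with simple trans-disubstituted olefins, for which the D-fructose-derived ketone gives the (R,R)-epoxide.

**Route**

Step 1
Reactants: 1 (2Z)-3-methylpent-2-en-4-yn-1-ol; 2 itaconic anhydride (3-methylideneoxolane-2,5-dione)
Product: 3 4-{[(2Z)-3-methylpent-2-en-4-yn-1-yl]oxy}-2-methylidene-4-oxobutanoic acid
Conditions: toluene, 70 °C
Reagents that add atoms: none
Why: Alcoholysis of the cyclic anhydride should occur at the non-conjugated, more electrophilic carbonyl and give the 4-monoester with the conjugated acid left free (regioselective anhydride ring opening); no stereocentre is formed and the Z olefin is untouched.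

Step 2
Reactants: 3
Product: 5 (2Z)-3-methylpent-2-en-4-yn-1-yl 3-(hydroxymethyl)but-3-enoate, via mixed carbonic anhydride 4 (not isolated)
Conditions: i-BuOCOCl, N-methylmorpholine, THF, −15 °C; then NaBH4, H2O, −15 → 0 °C
Reagents that add atoms: none
Why: Reduction of a carboxylic acid through its mixed carbonic anhydride with NaBH4 should convert only the activated acyl group into the allylic alcohol and leave the ester, alkyne and alkenes; the cold, short reaction and direct silylation of the crude product guard against lactonization of the γ-hydroxy ester.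

Step 3
Reactants: 5
Product: 6 (2Z)-3-methylpent-2-en-4-yn-1-yl 3-({[tert-butyl(dimethyl)silyl]oxy}methyl)but-3-enoate
Conditions: TBSCl, imidazole, DMF, 0 °C → rt
Reagents that add atoms: tert-butyl(chloro)dimethylsilane, CC(C)(C)[Si](C)(C)Cl
Why: Standard silylation of a primary allylic alcohol (silyl ether formation) should give an ether that lasts until the final fluoride treatment.

Step 4
Reactants: 6
Product: 9 (2R,3R)-2-(3-{[tert-butyl(dimethyl)silyl]oxy}prop-1-en-2-yl)-3-ethynyl-3-methylpent-4-enoic acid, via boron enolate 7 (not isolated), via acyloxyborane 8 (not isolated)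
Conditions: (4R,5R)-2-bromo-1,3-bis{[3,5-bis(trifluoromethyl)phenyl]sulfonyl}-4,5-diphenyl-1,3,2-diazaborolidine (made from the (R,R)-bis-sulfonamide and BBr3 in CH2Cl2, volatiles removed), Et3N, toluene–hexane, −78 °C, then −20 → 4 °C; aqueous work-up
Reagents that add atoms: none
Why: Enantioselective boron-enolate Ireland–Claisen rearrangement: soft enolization in a non-polar medium should give the E(O) dienolate 7, which rearranges through a chair transition state with the ethynyl group of the Z olefin axial and so sets the future C3 and C4 in the required relative sense, while the C2-symmetric bis-sulfonamide on boron selects the enolate face and hence the (2R,3R) series.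

Step 5
Reactants: 9
Product: 10 (2R,3R)-2-(3-{[tert-butyl(dimethyl)silyl]oxy}prop-1-en-2-yl)-3-ethynyl-3-methylpent-4-en-1-ol
Conditions: LiAlH4, THF, 0 °C → rt
Reagents that add atoms: none
Why: Hydride reduction of the carboxylic acid to the primary alcohol (LiAlH4 reduction) should leave the isolated alkyne, the alkenes and the silyl ether alone and does not touch the two stereocentres.

Step 6
Reactants: 10
Product: 13 (4R,5R)-5-(3-{[tert-butyl(dimethyl)silyl]oxy}prop-1-en-2-yl)-4-ethenyl-4-methyloxan-2-ol (both anomers), via alkenylboronate 11 (not isolated), via hydroxy aldehyde 12 (not isolated)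
Conditions: B2pin2, CuCl (5 mol%), Xantphos, NaOt-Bu, MeOH, THF, rt; then 30% H2O2, NaH2PO4/Na2HPO4 buffer (pH 7), 0 °C
Reagents that add atoms: hydrogen peroxide, OO
Why: Copper-catalysed β-selective syn-hydroboration of the terminal alkyne (borylcupration, then protonation by MeOH) is chemoselective over the three alkenes, and oxidation of the alkenylboronate should give the aldehyde, which the primary hydroxyl captures as the six-membered lactol (anti-Markovnikov alkyne hydration by hydroboration–oxidation).

Step 7
Reactants: 14 2-(bromomethyl)prop-2-enoic acid; 15 2-(trimethylsilyl)ethanol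
Product: 17 2-(trimethylsilyl)ethyl 2-(bromomethyl)prop-2-enoate, via acid chloride 16 (not isolated)
Conditions: (COCl)2, DMF (cat.), CH2Cl2, 0 °C → rt; then 15, pyridine, −20 → 0 °C
Reagents that add atoms: none
Why: Esterification through the acid chloride (acyl chloride alcoholysis) avoids nucleophilic acylation catalysts that the allylic bromide would alkylate.

Step 8
Reactants: 17; 18 triethyl phosphite
Product: 19 2-(trimethylsilyl)ethyl 2-[(diethoxyphosphoryl)methyl]prop-2-enoate
Conditions: neat, 80 °C
Reagents that add atoms: none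
Why: Michaelis–Arbuzov reaction of the allylic bromide should give the allylic phosphonate, the SN2 and SN2' paths leading to the same product.

Step 9
Reactants: 13; 19
Product: 20 2-(trimethylsilyl)ethyl (3E,6R,7R)-7-(3-{[tert-butyl(dimethyl)silyl]oxy}prop-1-en-2-yl)-6-ethenyl-8-hydroxy-6-methyl-2-methylideneoct-3-enoate
Conditions: 19 (2.2 equiv), NaN(SiMe3)2, THF, −78 °C; then 13, −78 → 0 °C
Reagents that add atoms: none
Why: Horner–Wadsworth–Emmons olefination of the open hydroxy aldehyde form of the lactol with the allylic phosphonate anion should give the E-configured 2-(alkoxycarbonyl)-1,3-diene and free the primary hydroxyl that becomes the C2 aldehyde, the excess anion serving as the base that opens the lactol.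

Step 10
Reactants: 20
Product: 21 2-(trimethylsilyl)ethyl 2-{(2S,3S)-3-[(2R,3R)-3-(3-{[tert-butyl(dimethyl)silyl]oxy}prop-1-en-2-yl)-2-ethenyl-4-hydroxy-2-methylbutyl]oxiran-2-yl}prop-2-enoate
Conditions: L-fructose-derived enantiomer of the Shi ketone (30 mol%), KHSO5 (Oxone), K2CO3, Bu4NHSO4, MeCN–CH2(OMe)2/aq. Na2B4O7 buffer, −10 → 0 °C
Reagents that add atoms: potassium peroxymonosulfate, [K+].[O-]S(=O)(=O)OO
Why: Shi asymmetric epoxidation: the chiral dioxirane should attack the conjugated trans-disubstituted alkene, the most electron-rich and best-recognized olefin of 20, through the spiro transition state and so set the future C6 and the adjacent allylic carbon as S,S under catalyst control, the terminal and ester-bearing alkenes reacting more slowly.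

Step 11
Reactants: 21
Product: 22 2-(trimethylsilyl)ethyl 2-{(2S,3S)-3-[(2R,3R)-3-(3-{[tert-butyl(dimethyl)silyl]oxy}prop-1-en-2-yl)-2-ethenyl-2-methyl-4-oxobutyl]oxiran-2-yl}prop-2-enoate
Conditions: Dess–Martin periodinane, NaHCO3, CH2Cl2, 0 °C
Reagents that add atoms: none
Why: Buffered Dess–Martin oxidation of the primary alcohol should give the α-branched β,γ-unsaturated aldehyde without epimerization at the future C3 or opening of the vinyl epoxide; the aldehyde is used at once.

Step 12
Reactants: 22
Product: 24 2-(trimethylsilyl)ethyl 2-[(1R,2S,3R,4R,6S)-3-(3-{[tert-butyl(dimethyl)silyl]oxy}prop-1-en-2-yl)-4-ethenyl-2,6-dihydroxy-4-methylcyclohexyl]prop-2-enoate, via allylindium species 23 (not isolated)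
Conditions: Pd(PPh3)4 (5 mol%), InI (1.5 equiv), THF/H2O (4:1), rt
Reagents that add atoms: none
Why: Proposed new method: zerovalent palladium ionizes the allylic C–O bond of the vinyl epoxide to a 2-(alkoxycarbonyl)allyl palladium alkoxide, reductive transmetalation with InI turns it into the nucleophilic allylindium 23 of trivalent indium, and this adds through its γ-carbon to the tethered aldehyde; the closest known reactions are the intermolecular Pd/InI umpolung allylation of aldehydes with vinyl oxiranes to 2-vinyl-1,3-diols and the metal-mediated cyclization of ω-formyl 2-(bromomethyl)acrylates to cis-fused α-methylene lactones. The cyclohexane closes by 6-exo-trig attack on the aldehyde with allylic transposition (SE2'), so that the CH2–In carbon becomes the exocyclic methylene and C1–C2 is the only bond formed, attack through the α-carbon being excluded because it would need an eight-membered ring. C1 is controlled by the C6 stereocentre: the forming ring takes the chair in which the C6 hydroxyl and the C3 side chain are equatorial (vinyl axial at C4), which places the acrylate equatorial and trans to the C6 oxygen. C2 is controlled by the closed six-membered Zimmerman–Traxler array fused to that chair, because the (Z)-allylindium (C6 cis to CH2In, the geometry favoured by the ester and reached from either allyl isomer by metallotropic shift) can only be fused in the cis-decalin-like way, which puts the new hydroxyl axial and cis to the acrylate. The step is stereoconvergent at the allylic epoxide carbon, whose configuration is erased on ionization, so it needs only the C3/C4 pair from step 4 and C6 from step 10; water keeps the C6 oxygen off indium and so disfavours the chelated alternative, which would in addition force the C3 side chain and the C4 methyl into axial positions. Chemoselectivity over palladium-mediated isomerization of the vinyl epoxide is secured by an excess of InI, and the ester survives so that the cis γ-hydroxy ester can be isolated without lactonization.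

Step 13
Reactants: 25 3-methylfuran-2(5H)-one
Product: 28 (2Z)-4-{[tert-butyl(dimethyl)silyl]oxy}-2-methylbut-2-enoic acid, via sodium hydroxy carboxylate 26 (not isolated), via bis-silyl derivative 27 (not isolated)
Conditions: NaOH, H2O/MeOH, rt, then evaporation; TBSCl, imidazole, DMF, rt; then K2CO3, MeOH/THF/H2O, rt; citric acid to pH 4
Reagents that add atoms: sodium hydroxide, [Na+].[OH-]; tert-butyl(chloro)dimethylsilane, CC(C)(C)[Si](C)(C)Cl
Why: Saponification of the butenolide fixes the Z geometry of the hydroxy acid, bis-silylation traps it before relactonization and mild carbonate methanolysis cleaves only the silyl ester (lactone hydrolysis, silylation and selective silyl ester cleavage).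

Step 14
Reactants: 28
Product: 30 (2Z)-4-(acetyloxy)-2-methylbut-2-enoic acid, via mixed acetic anhydride 29 (not isolated)
Conditions: Ac2O, Cu(OTf)2 (5 mol%), CH2Cl2, rt; then THF/H2O
Reagents that add atoms: acetic anhydride, CC(=O)OC(C)=O
Why: Lewis acid-catalysed direct exchange of a silyl ether for an acetate with Ac2O should never expose the free hydroxyl, so that relactonization to 25 cannot compete and the Z geometry is kept; aqueous work-up hydrolyses the mixed anhydride 29.

Step 15
Reactants: 24; 30
Product: 32 2-(trimethylsilyl)ethyl 2-[(1S,2S,3R,4R,6S)-6-{[(2Z)-4-(acetyloxy)-2-methylbut-2-enoyl]oxy}-3-(3-{[tert-butyl(dimethyl)silyl]oxy}prop-1-en-2-yl)-4-ethenyl-2-hydroxy-4-methylcyclohexyl]prop-2-enoate, via trichlorobenzoyl mixed anhydride 31 (not isolated)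
Conditions: 30, 2,4,6-trichlorobenzoyl chloride, Et3N, toluene, rt; then 24, DMAP, toluene, rt
Reagents that add atoms: none
Why: Yamaguchi esterification: the equatorial C6 hydroxyl should be acylated in preference to the axial C2 hydroxyl, which is flanked by two branched ring carbons, and the mixed-anhydride method is the one that couples Z-configured 2-methylbut-2-enoic acids without isomerization.

Step 16
Reactants: 32
Product: 33 2-[(1S,2S,3R,4R,6S)-6-{[(2Z)-4-(acetyloxy)-2-methylbut-2-enoyl]oxy}-4-ethenyl-2-hydroxy-3-(3-hydroxyprop-1-en-2-yl)-4-methylcyclohexyl]prop-2-enoic acid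
Conditions: TASF [(Me2N)3S+ Me3SiF2−], DMF, 0 °C → rt; then AcOH/NaOAc buffer (pH 5)
Reagents that add atoms: none
Why: Fluoride-induced cleavage of the 2-(trimethylsilyl)ethyl ester (β-elimination of ethene) and of the silyl ether should unveil the acid as its carboxylate under non-acidic conditions, so that the cis γ-hydroxy acid is not driven to the lactone and the acetate and the Z enoate ester survive; mild buffering gives the free acid.

**Compound list**

1 | (2Z)-3-methylpent-2-en-4-yn-1-ol | C#C/C(C)=C\CO | starting material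
2 | itaconic anhydride (3-methylideneoxolane-2,5-dione) | C=C1CC(=O)OC1=O | starting material
3 | 4-{[(2Z)-3-methylpent-2-en-4-yn-1-yl]oxy}-2-methylidene-4-oxobutanoic acid | C#C/C(C)=C\COC(=O)CC(=C)C(=O)O | intermediate
4 | mixed anhydride of 3 with isobutyl carbonic acid | C#C/C(C)=C\COC(=O)CC(=C)C(=O)OC(=O)OCC(C)C | intermediate (not isolated)
5 | (2Z)-3-methylpent-2-en-4-yn-1-yl 3-(hydroxymethyl)but-3-enoate | C#C/C(C)=C\COC(=O)CC(=C)CO | intermediate
6 | (2Z)-3-methylpent-2-en-4-yn-1-yl 3-({[tert-butyl(dimethyl)silyl]oxy}methyl)but-3-enoate | C#C/C(C)=C\COC(=O)CC(=C)CO[Si](C)(C)C(C)(C)C | intermediate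
7 | E(O) boron dienolate of 6 (the dienyl substituent trans to O–B, boron bearing the (R,R)-bis-sulfonamide) | C#C/C(C)=C\CO/C(OB1N(S(=O)(=O)c2cc(cc(c2)C(F)(F)F)C(F)(F)F)[C@H](c2ccccc2)[C@@H](c2ccccc2)N1S(=O)(=O)c1cc(cc(c1)C(F)(F)F)C(F)(F)F)=C\C(=C)CO[Si](C)(C)C(C)(C)C | intermediate (not isolated)
8 | acyloxyborane of acid 9 with the (R,R)-diazaborolidine | C=C[C@@](C)(C#C)[C@@H](C(=O)OB1N(S(=O)(=O)c2cc(cc(c2)C(F)(F)F)C(F)(F)F)[C@H](c2ccccc2)[C@@H](c2ccccc2)N1S(=O)(=O)c1cc(cc(c1)C(F)(F)F)C(F)(F)F)C(=C)CO[Si](C)(C)C(C)(C)C | intermediate (not isolated)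
9 | (2R,3R)-2-(3-{[tert-butyl(dimethyl)silyl]oxy}prop-1-en-2-yl)-3-ethynyl-3-methylpent-4-enoic acid | C=C[C@@](C)(C#C)[C@@H](C(=O)O)C(=C)CO[Si](C)(C)C(C)(C)C | intermediate
10 | (2R,3R)-2-(3-{[tert-butyl(dimethyl)silyl]oxy}prop-1-en-2-yl)-3-ethynyl-3-methylpent-4-en-1-ol | C=C[C@@](C)(C#C)[C@@H](CO)C(=C)CO[Si](C)(C)C(C)(C)C | intermediate
11 | pinacol (E)-alkenylboronate of 10 (ethynyl turned into (E)-CH=CH–Bpin, stereocentres unchanged) | C=C[C@@](C)(/C=C/B1OC(C)(C)C(C)(C)O1)[C@@H](CO)C(=C)CO[Si](C)(C)C(C)(C)C | intermediate (not isolated)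
12 | (3R,4R)-4-(3-{[tert-butyl(dimethyl)silyl]oxy}prop-1-en-2-yl)-3-ethenyl-5-hydroxy-3-methylpentanal | C=C[C@@](C)(CC=O)[C@@H](CO)C(=C)CO[Si](C)(C)C(C)(C)C | intermediate (not isolated)
13 | (4R,5R)-5-(3-{[tert-butyl(dimethyl)silyl]oxy}prop-1-en-2-yl)-4-ethenyl-4-methyloxan-2-ol (both anomers) | C=C[C@@]1(C)CC(O)OC[C@H]1C(=C)CO[Si](C)(C)C(C)(C)C | intermediate
14 | 2-(bromomethyl)prop-2-enoic acid | C=C(CBr)C(=O)O | starting material
15 | 2-(trimethylsilyl)ethanol | C[Si](C)(C)CCO | starting material
16 | 2-(bromomethyl)prop-2-enoyl chloride | C=C(CBr)C(Cl)=O | intermediate (not isolated)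
17 | 2-(trimethylsilyl)ethyl 2-(bromomethyl)prop-2-enoate | C=C(CBr)C(=O)OCC[Si](C)(C)C | intermediate
18 | triethyl phosphite | CCOP(OCC)OCC | starting material
19 | 2-(trimethylsilyl)ethyl 2-[(diethoxyphosphoryl)methyl]prop-2-enoate | C=C(CP(=O)(OCC)OCC)C(=O)OCC[Si](C)(C)C | intermediate
20 | 2-(trimethylsilyl)ethyl (3E,6R,7R)-7-(3-{[tert-butyl(dimethyl)silyl]oxy}prop-1-en-2-yl)-6-ethenyl-8-hydroxy-6-methyl-2-methylideneoct-3-enoate | C=C[C@@](C)(C/C=C/C(=C)C(=O)OCC[Si](C)(C)C)[C@@H](CO)C(=C)CO[Si](C)(C)C(C)(C)C | intermediate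
21 | 2-(trimethylsilyl)ethyl 2-{(2S,3S)-3-[(2R,3R)-3-(3-{[tert-butyl(dimethyl)silyl]oxy}prop-1-en-2-yl)-2-ethenyl-4-hydroxy-2-methylbutyl]oxiran-2-yl}prop-2-enoate | C=C[C@@](C)(C[C@@H]1O[C@H]1C(=C)C(=O)OCC[Si](C)(C)C)[C@@H](CO)C(=C)CO[Si](C)(C)C(C)(C)C | intermediate
22 | 2-(trimethylsilyl)ethyl 2-{(2S,3S)-3-[(2R,3R)-3-(3-{[tert-butyl(dimethyl)silyl]oxy}prop-1-en-2-yl)-2-ethenyl-2-methyl-4-oxobutyl]oxiran-2-yl}prop-2-enoate | C=C[C@@](C)(C[C@@H]1O[C@H]1C(=C)C(=O)OCC[Si](C)(C)C)[C@@H](C=O)C(=C)CO[Si](C)(C)C(C)(C)C | intermediate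
23 | (Z)-allylindium species from 22 (open-chain aldehyde, free hydroxyl at the future C6, CH2–In(OH)I cis to the carbinol carbon) | C=C[C@@](C)(C[C@H](O)/C=C(\C[In](I)O)C(=O)OCC[Si](C)(C)C)[C@@H](C=O)C(=C)CO[Si](C)(C)C(C)(C)C | intermediate (not isolated)
24 | 2-(trimethylsilyl)ethyl 2-[(1R,2S,3R,4R,6S)-3-(3-{[tert-butyl(dimethyl)silyl]oxy}prop-1-en-2-yl)-4-ethenyl-2,6-dihydroxy-4-methylcyclohexyl]prop-2-enoate | C=C[C@@]1(C)C[C@H](O)[C@@H](C(=C)C(=O)OCC[Si](C)(C)C)[C@@H](O)[C@H]1C(=C)CO[Si](C)(C)C(C)(C)C | intermediate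
25 | 3-methylfuran-2(5H)-one | CC1=CCOC1=O | starting material
26 | sodium (2Z)-4-hydroxy-2-methylbut-2-enoate | [Na+].[O-]C(=O)/C(C)=C\CO | intermediate (not isolated)
27 | tert-butyl(dimethyl)silyl (2Z)-4-{[tert-butyl(dimethyl)silyl]oxy}-2-methylbut-2-enoate | CC(C)(C)[Si](C)(C)OC(=O)/C(C)=C\CO[Si](C)(C)C(C)(C)C | intermediate (not isolated)
28 | (2Z)-4-{[tert-butyl(dimethyl)silyl]oxy}-2-methylbut-2-enoic acid | OC(=O)/C(C)=C\CO[Si](C)(C)C(C)(C)C | intermediate
29 | acetic (2Z)-4-(acetyloxy)-2-methylbut-2-enoic anhydride | CC(=O)OC(=O)/C(C)=C\COC(C)=O | intermediate (not isolated)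
30 | (2Z)-4-(acetyloxy)-2-methylbut-2-enoic acid | OC(=O)/C(C)=C\COC(C)=O | intermediate
31 | (2Z)-4-(acetyloxy)-2-methylbut-2-enoic 2,4,6-trichlorobenzoic anhydride | O=C(OC(=O)/C(C)=C\COC(C)=O)c1c(Cl)cc(Cl)cc1Cl | intermediate (not isolated)
32 | 2-(trimethylsilyl)ethyl 2-[(1S,2S,3R,4R,6S)-6-{[(2Z)-4-(acetyloxy)-2-methylbut-2-enoyl]oxy}-3-(3-{[tert-butyl(dimethyl)silyl]oxy}prop-1-en-2-yl)-4-ethenyl-2-hydroxy-4-methylcyclohexyl]prop-2-enoate | C=C[C@@]1(C)C[C@H](OC(=O)/C(C)=C\COC(C)=O)[C@@H](C(=C)C(=O)OCC[Si](C)(C)C)[C@@H](O)[C@H]1C(=C)CO[Si](C)(C)C(C)(C)C | intermediate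
33 | 2-[(1S,2S,3R,4R,6S)-6-{[(2Z)-4-(acetyloxy)-2-methylbut-2-enoyl]oxy}-4-ethenyl-2-hydroxy-3-(3-hydroxyprop-1-en-2-yl)-4-methylcyclohexyl]prop-2-enoic acid | C=C[C@@]1(C)C[C@H](OC(=O)/C(C)=C\COC(C)=O)[C@@H](C(=C)C(=O)O)[C@@H](O)[C@H]1C(=C)CO | target

**Step count and risks**

Total steps: 16. Longest linear sequence: 12 (steps 1–6, 9–12, 15, 16); steps 7–8 and 13–14 are side branches.

Steps most likely to fail:

1. Step 12 (proposed new method). The reductive transmetalation may be too slow, so that the palladium-bound allyl alkoxide isomerizes or is captured by the aldehyde oxygen, or closure may run through the indium-chelated array with loss of control at C1 and C2. The fallback uses known chemistry and sets out from 22. MgBr2·OEt2 in Et2O at −20 °C should open the vinyl epoxide in the SN2' sense at the acrylate methylene to the δ-hydroxy (Z)-allylic bromide, which rests as the lactol 2-(trimethylsilyl)ethyl (2Z)-2-(bromomethyl)-3-[(2S,4R,5R)-5-(3-{[tert-butyl(dimethyl)silyl]oxy}prop-1-en-2-yl)-4-ethenyl-6-hydroxy-4-methyloxan-2-yl]prop-2-enoate F1. In metal (powder) in THF/H2O should then effect the intramolecular Barbier allylation of the lactol, the established cyclization type of ω-formyl 2-(bromomethyl)acrylates, and the route is rejoined at 24.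

2. Step 4. Enantio- or diastereocontrol may be insufficient with this enyne and dienolate, or the silyl ether may be lost to the Lewis acidic boron bromide. The fallback sets out from 6. A lithium-enolate Ireland–Claisen rearrangement (LiN(i-Pr)2, Me3SiCl/Et3N, THF, −78 °C → rt), whose kinetic E(O) enolate leads to the same relative configuration, should give racemic (2R*,3R*)-2-(3-{[tert-butyl(dimethyl)silyl]oxy}prop-1-en-2-yl)-3-ethynyl-3-methylpent-4-enoic acid F2. Classical resolution by crystallization of the 1-phenylethylammonium (2R,3R)-carboxylate F3 (from the amine enantiomer that furnishes it as the less soluble salt), followed by acidification, rejoins the route at 9.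

3. Step 9. The acrylate-bearing phosphonate anion may self-condense, attack through its γ-carbon, or give poor E geometry. The fallback sets out from 13. The boron variant of the Takai olefination (Cl2CHBpin, CrCl2, LiI, THF) should give (2R,3R,5E)-2-(3-{[tert-butyl(dimethyl)silyl]oxy}prop-1-en-2-yl)-3-ethenyl-3-methyl-6-(4,4,5,5-tetramethyl-1,3,2-dioxaborolan-2-yl)hex-5-en-1-ol F4. Suzuki–Miyaura coupling (Pd(dppf)Cl2, K3PO4, THF/H2O) with 2-(trimethylsilyl)ethyl 2-bromoprop-2-enoate F5, made from 2-bromoprop-2-enoic acid and 15 with dicyclohexylcarbodiimide, rejoins the route at 20.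

**Further compounds**

F1 | step 12 | 2-(trimethylsilyl)ethyl (2Z)-2-(bromomethyl)-3-[(2S,4R,5R)-5-(3-{[tert-butyl(dimethyl)silyl]oxy}prop-1-en-2-yl)-4-ethenyl-6-hydroxy-4-methyloxan-2-yl]prop-2-enoate | C=C[C@@]1(C)C[C@@H](/C=C(\CBr)C(=O)OCC[Si](C)(C)C)OC(O)[C@H]1C(=C)CO[Si](C)(C)C(C)(C)C
F2 | step 4 | racemic (2R*,3R*)-2-(3-{[tert-butyl(dimethyl)silyl]oxy}prop-1-en-2-yl)-3-ethynyl-3-methylpent-4-enoic acid | C=C[C@@](C)(C#C)[C@@H](C(=O)O)C(=C)CO[Si](C)(C)C(C)(C)C.C=C[C@](C)(C#C)[C@H](C(=O)O)C(=C)CO[Si](C)(C)C(C)(C)C
F3 | step 4 | 1-phenylethylammonium (2R,3R)-2-(3-{[tert-butyl(dimethyl)silyl]oxy}prop-1-en-2-yl)-3-ethynyl-3-methylpent-4-enoate (single enantiomer of the cation, drawn without its configuration) | C=C[C@@](C)(C#C)[C@@H](C(=O)[O-])C(=C)CO[Si](C)(C)C(C)(C)C.CC([NH3+])c1ccccc1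
F4 | step 9 | (2R,3R,5E)-2-(3-{[tert-butyl(dimethyl)silyl]oxy}prop-1-en-2-yl)-3-ethenyl-3-methyl-6-(4,4,5,5-tetramethyl-1,3,2-dioxaborolan-2-yl)hex-5-en-1-ol | C=C[C@@](C)(C/C=C/B1OC(C)(C)C(C)(C)O1)[C@@H](CO)C(=C)CO[Si](C)(C)C(C)(C)C
F5 | step 9 | 2-(trimethylsilyl)ethyl 2-bromoprop-2-enoate | C=C(Br)C(=O)OCC[Si](C)(C)C
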